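**Assumption:** the target is (2S)-8-geranylnaringenin exactly as encoded in the SMILES (E-geranyl at C8, 2S). Chloromethyl methyl ether, bases, acids and the catalyst are treated as reagents and carry no compound number.

## Retrosynthetic overview

- Target ⇐ (2S)-tris-MOM flavanone by acidic removal of three MOM ethers; the (2S) enantiomer is taken from the racemic flavanone by a catalytic transfer-hydrogenation kinetic resolution.
- Racemic flavanone ⇐ 2'-hydroxychalcone by intramolecular oxa-Michael closure. Ring C is the only ring formed and it is formed last; rings A and B come from aromatic starting materials.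
- Chalcone ⇐ Claisen–Schmidt aldol condensation (key C–C bond, Cα–Cβ) of a geranylated 2-hydroxy-4,6-bis(MOM)acetophenone with 4-(MOM-oxy)benzaldehyde.
- Acetophenone ⇐ 2,4,6-trihydroxyacetophenone by C-geranylation, then chelation-controlled bis-MOM protection that leaves free only the hydroxyl between acetyl and geranyl, which fixes geranyl at C8.

## Route

**Step 1**
Reactants: 1 2,4,6-trihydroxyacetophenone; 2 geranyl bromide ((2E)-1-bromo-3,7-dimethylocta-2,6-diene)
Product: 3 1-{3-[(2E)-3,7-dimethylocta-2,6-dien-1-yl]-2,4,6-trihydroxyphenyl}ethan-1-one (3-geranylphloroacetophenone)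
Conditions: DBU (1.1 equiv), 1 (1.5 equiv), THF, 0 °C → rt, 24 h; chromatography
Reagents that add atoms: none
Why: Base-mediated C-alkylation (SN2 on the primary allylic bromide) of the vinylogous-acid phloroglucinol anion occurs at the equivalent C3/C5 positions, so mono-C-geranylation gives a single regioisomer with the E-olefin untouched and no stereocenter formed.

**Step 2**
Reactants: 3 3-geranylphloroacetophenone
Product: 4 1-{3-[(2E)-3,7-dimethylocta-2,6-dien-1-yl]-2-hydroxy-4,6-bis(methoxymethoxy)phenyl}ethan-1-one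
Conditions: MOMCl (2.2 equiv), iPr2NEt (2.5 equiv), CH2Cl2, 0 °C → rt, 3 h
Reagents that add atoms: chloromethyl methyl ether (MOMCl), COCCl
Why: Chelation-controlled Williamson-type O-alkylation, in which the 2-OH (buttressed by the geranyl group) stays locked in the hydrogen bond to the acetyl carbonyl while the 4-OH and the non-chelated 6-OH are etherified, leaving free exactly the oxygen that must become O1 (regiochemistry to be confirmed by NOE from H-5 to both OCH2O groups).

**Step 3**
Reactants: 5 4-hydroxybenzaldehyde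
Product: 6 4-(methoxymethoxy)benzaldehyde
Conditions: MOMCl (1.3 equiv), iPr2NEt (1.5 equiv), CH2Cl2, 0 °C → rt
Reagents that add atoms: chloromethyl methyl ether (MOMCl), COCCl
Why: Phenol O-alkylation (MOM ether formation) masks the acidic phenol so that the aldehyde stays electrophilic under the strongly basic condensation.

**Step 4**
Reactants: 4 geranylated 2-hydroxy-4,6-bis(MOM)acetophenone; 6 4-(methoxymethoxy)benzaldehyde
Product: 8 (2E)-1-{3-[(2E)-3,7-dimethylocta-2,6-dien-1-yl]-2-hydroxy-4,6-bis(methoxymethoxy)phenyl}-3-[4-(methoxymethoxy)phenyl]prop-2-en-1-one, via β-hydroxy ketone aldol adduct 7 (not isolated)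
Conditions: KOH (10 equiv), 6 (1.3 equiv), EtOH/H2O (4:1), 0 °C → rt, 36 h, Ar
Reagents that add atoms: none
Why: Claisen–Schmidt (crossed aldol) condensation in which the methyl ketone enolate adds to the non-enolisable aldehyde and the β-hydroxy ketone loses water by E1cB to the conjugated E-enone, the MOM ethers and geranyl chain being inert to KOH and the transient carbinol stereocenter being destroyed.

**Step 5**
Reactants: 8 2'-hydroxychalcone
Product: 9 racemic 8-[(2E)-3,7-dimethylocta-2,6-dien-1-yl]-5,7-bis(methoxymethoxy)-2-[4-(methoxymethoxy)phenyl]-2,3-dihydro-4H-chromen-4-one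
Conditions: NaOAc (10 equiv), EtOH, reflux, 36 h; recovered 8 recycled
Reagents that add atoms: none
Why: Intramolecular oxa-Michael addition (the classical chalcone–flavanone isomerisation) of the only free phenol onto the enone closes ring C with geranyl at C8, and the new C2 stereocenter forms without control, giving the racemate.

**Step 6**
Reactants: 9 racemic tris-MOM 8-geranylflavanone
Product: 10 (2S)-8-[(2E)-3,7-dimethylocta-2,6-dien-1-yl]-5,7-bis(methoxymethoxy)-2-[4-(methoxymethoxy)phenyl]-2,3-dihydro-4H-chromen-4-one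
Conditions: Cp*RhCl[(R,R)-TsDPEN] (1 mol %), HCO2H/Et3N (5:2), EtOAc, 40 °C, stopped at ca. 53% conversion (chiral HPLC); chromatography (maximum yield 50%)
Reagents that add atoms: none
Why: Noyori-type asymmetric transfer hydrogenation used as a kinetic resolution, in which the (R,R)-catalyst delivers hydride to the carbonyl face giving the 4R alcohol, a face that is unhindered (anti to the 2-aryl group) only in the (2R)-ketone, so that enantiomer is reduced to the cis-(2R,4R)-flavan-4-ol while the (2S)-ketone is recovered in high ee with the isolated alkenes untouched; C2 is selected here, not newly made.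

**Step 7**
Reactants: 10 (2S)-tris-MOM 8-geranylflavanone
Product: 11 sophoraflavanone A, (2S)-8-[(2E)-3,7-dimethylocta-2,6-dien-1-yl]-5,7-dihydroxy-2-(4-hydroxyphenyl)-2,3-dihydro-4H-chromen-4-one
Conditions: 3 M aq. HCl, MeOH, 45 °C, 2 h, Ar; NaHCO3 work-up to pH 6
Reagents that add atoms: none
Why: Acid-catalysed acetal cleavage (transacetalisation to dimethoxymethane) unmasks the three phenols under conditions mild enough to spare the geranyl olefins and the C2 configuration, since flavanones do not ring-open under dilute acid.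

## Compound list

1 | 2,4,6-trihydroxyacetophenone | CC(=O)c1c(O)cc(O)cc1O | starting material
2 | geranyl bromide, (2E)-1-bromo-3,7-dimethylocta-2,6-diene | CC(C)=CCC/C(C)=C/CBr | starting material
3 | 1-{3-[(2E)-3,7-dimethylocta-2,6-dien-1-yl]-2,4,6-trihydroxyphenyl}ethan-1-one | CC(C)=CCC/C(C)=C/Cc1c(O)cc(O)c(C(C)=O)c1O | intermediate
4 | 1-{3-[(2E)-3,7-dimethylocta-2,6-dien-1-yl]-2-hydroxy-4,6-bis(methoxymethoxy)phenyl}ethan-1-one | CC(C)=CCC/C(C)=C/Cc1c(OCOC)cc(OCOC)c(C(C)=O)c1O | intermediate
5 | 4-hydroxybenzaldehyde | O=Cc1ccc(O)cc1 | starting material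
6 | 4-(methoxymethoxy)benzaldehyde | COCOc1ccc(C=O)cc1 | intermediate
7 | racemic 1-{3-geranyl-2-hydroxy-4,6-bis(methoxymethoxy)phenyl}-3-hydroxy-3-[4-(methoxymethoxy)phenyl]propan-1-one (aldol adduct, not isolated) | CC(C)=CCC/C(C)=C/Cc1c(OCOC)cc(OCOC)c(C(=O)CC(O)c2ccc(OCOC)cc2)c1O | intermediate
8 | (2E)-1-{3-geranyl-2-hydroxy-4,6-bis(methoxymethoxy)phenyl}-3-[4-(methoxymethoxy)phenyl]prop-2-en-1-one | CC(C)=CCC/C(C)=C/Cc1c(OCOC)cc(OCOC)c(C(=O)/C=C/c2ccc(OCOC)cc2)c1O | intermediate
9 | racemic 8-geranyl-5,7-bis(methoxymethoxy)-2-[4-(methoxymethoxy)phenyl]-2,3-dihydro-4H-chromen-4-one | CC(C)=CCC/C(C)=C/Cc1c(OCOC)cc(OCOC)c2c1OC(c1ccc(OCOC)cc1)CC2=O | intermediate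
10 | (2S)-8-geranyl-5,7-bis(methoxymethoxy)-2-[4-(methoxymethoxy)phenyl]-2,3-dihydro-4H-chromen-4-one | CC(C)=CCC/C(C)=C/Cc1c(OCOC)cc(OCOC)c2c1O[C@H](c1ccc(OCOC)cc1)CC2=O | intermediate
11 | sophoraflavanone A, (2S)-8-geranyl-5,7-dihydroxy-2-(4-hydroxyphenyl)-2,3-dihydro-4H-chromen-4-one | CC(C)=CCC/C(C)=C/Cc1c(O)cc(O)c2c1O[C@H](c1ccc(O)cc1)CC2=O | target

## Step count

Total: 7 steps. Longest linear sequence: 6 steps (steps 1, 2, 4, 5, 6, 7; 1 → 3 → 4 → 8 → 9 → 10 → 11); step 3 is a one-step side branch.

## Three steps most likely to fail, with fallbacks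

**Step 1 (C-geranylation).** O-alkylation and double C-alkylation compete, so the yield is expected to be only about 30–45%. The fallback sets out from geranyl bromide 2 and comes back to the route at 3. Commercial phloroglucinol is exhaustively protected (NaH, MOMCl, DMF) to 1,3,5-tris(methoxymethoxy)benzene F1. Directed ortho-lithiation between two MOM ethers (n-BuLi, THF, 0 °C) and alkylation of the aryllithium with 2 gives 2-geranyl-1,3,5-tris(methoxymethoxy)benzene F2. A second lithiation at the remaining position flanked by two MOM ethers (n-BuLi, TMEDA, THF, −20 °C) and quench with N-methoxy-N-methylacetamide gives 1-[3-geranyl-2,4,6-tris(methoxymethoxy)phenyl]ethan-1-one F3. Treatment with HCl in MeOH at 40 °C removes all three MOM groups and delivers 3.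

**Step 2 (regioselective bis-protection).** The 2-OH and 6-OH may be discriminated only moderately, giving some of the 6-hydroxy isomer that would lead to the 6-geranyl series. The fallback sets out from 3 and comes back to the route at 11; it replaces selective protection by separation of ring-closure regioisomers with recycling.
- 3 is protected only at the non-chelated para hydroxyl (MOMCl 1.05 equiv, iPr2NEt, CH2Cl2, −10 °C) to give 1-{3-geranyl-2,6-dihydroxy-4-(methoxymethoxy)phenyl}ethan-1-one F4.
- Claisen–Schmidt condensation of F4 with 6 (KOH, EtOH) gives the 2',6'-dihydroxychalcone F5.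
- NaOAc in refluxing EtOH closes ring C through either ortho hydroxyl, giving racemic 8-geranyl-5-hydroxy-7-(methoxymethoxy)-2-[4-(methoxymethoxy)phenyl]chroman-4-one F6 and its 6-geranyl isomer F7.
- F6 and F7 are separated on silica; F7 is re-equilibrated through F5 under the same base conditions and recycled.
- F6 is resolved by the same transfer-hydrogenation kinetic resolution as in step 6 to the (2S)-flavanone F8, and HCl/MeOH then gives 11.

**Step 6 (kinetic resolution).** The ketone flanked by the 5-MOM ether may be reduced too slowly or with too small a rate difference between enantiomers. The fallback sets out from 9 and comes back to the route at 10. Racemic 9 is separated by preparative chiral supercritical-fluid chromatography (amylose tris(3,5-dimethylphenylcarbamate) phase, CO2/iPrOH) into 10 and the (2R)-enantiomer F9. F9 is racemised back to 9 by base-mediated ring opening and re-closure through chalcone 8 (NaOAc, EtOH, reflux) and resubmitted.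

## Further compounds

F1 | step 1 | 1,3,5-tris(methoxymethoxy)benzene | COCOc1cc(OCOC)cc(OCOC)c1
F2 | step 1 | 2-[(2E)-3,7-dimethylocta-2,6-dien-1-yl]-1,3,5-tris(methoxymethoxy)benzene | CC(C)=CCC/C(C)=C/Cc1c(OCOC)cc(OCOC)cc1OCOC
F3 | step 1 | 1-{3-[(2E)-3,7-dimethylocta-2,6-dien-1-yl]-2,4,6-tris(methoxymethoxy)phenyl}ethan-1-one | CC(C)=CCC/C(C)=C/Cc1c(OCOC)cc(OCOC)c(C(C)=O)c1OCOC
F4 | step 2 | 1-{3-[(2E)-3,7-dimethylocta-2,6-dien-1-yl]-2,6-dihydroxy-4-(methoxymethoxy)phenyl}ethan-1-one | CC(C)=CCC/C(C)=C/Cc1c(OCOC)cc(O)c(C(C)=O)c1O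
F5 | step 2 | (2E)-1-{3-geranyl-2,6-dihydroxy-4-(methoxymethoxy)phenyl}-3-[4-(methoxymethoxy)phenyl]prop-2-en-1-one | CC(C)=CCC/C(C)=C/Cc1c(OCOC)cc(O)c(C(=O)/C=C/c2ccc(OCOC)cc2)c1O
F6 | step 2 | racemic 8-geranyl-5-hydroxy-7-(methoxymethoxy)-2-[4-(methoxymethoxy)phenyl]-2,3-dihydro-4H-chromen-4-one | CC(C)=CCC/C(C)=C/Cc1c(OCOC)cc(O)c2c1OC(c1ccc(OCOC)cc1)CC2=O
F7 | step 2 | racemic 6-geranyl-5-hydroxy-7-(methoxymethoxy)-2-[4-(methoxymethoxy)phenyl]-2,3-dihydro-4H-chromen-4-one | CC(C)=CCC/C(C)=C/Cc1c(OCOC)cc2c(c1O)C(=O)CC(c1ccc(OCOC)cc1)O2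
F8 | step 2 | (2S)-8-geranyl-5-hydroxy-7-(methoxymethoxy)-2-[4-(methoxymethoxy)phenyl]-2,3-dihydro-4H-chromen-4-one | CC(C)=CCC/C(C)=C/Cc1c(OCOC)cc(O)c2c1O[C@H](c1ccc(OCOC)cc1)CC2=O
F9 | step 6 | (2R)-8-geranyl-5,7-bis(methoxymethoxy)-2-[4-(methoxymethoxy)phenyl]-2,3-dihydro-4H-chromen-4-one | CC(C)=CCC/C(C)=C/Cc1c(OCOC)cc(OCOC)c2c1O[C@@H](c1ccc(OCOC)cc1)CC2=O
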